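Late in the epsilon run the flask still moves. Between 8.00 h and 10.0 h target climbs from 35.7% to 40.4% of the charge, while isomer of the product falls from 24.2% to 22.6%. So I ask who finishes before whom.

| flask | substrate | precatalyst | remark | time |
|---|---|---|---|---|
| epsilon | 0.30 M | 15 mM | run made earlier |  |
| zeta | 0.42 M | 15 mM | run made earlier |  |
| gamma | 0.66 M | 15 mM | run made earlier |  |
| north-east | 0.30 M (fed, over 5.00 h) | 15 mM | all but substrate at the start; substrate goes in evenly over 5.00 h, the run ends at 10 h | 10 h |
| north | 0.30 M | 15 mM | one stirred flow tank at steady state, fed with the mixture as stated, mean residence time 10 h |  |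
| west | 0.30 M | 15 mM | a single well-mixed tank run continuously and read at steady state, 100 h in it on average |  |
| east | 0.30 M | 15 mM | everything together in a closed stirred flask, run for 10 h | 10 h |

| run | time / h | target / % | isomer of the product / % |
|---|---|---|---|
| epsilon | 1.50 | 4.6 | 24.1 |
| epsilon | 3.00 | 11.8 | 30.2 |
| epsilon | 5.00 | 23.2 | 29.6 |
| epsilon | 6.00 | 27.8 | 28.1 |
| epsilon | 8.00 | 35.7 | 24.2 |
| epsilon | 10.0 | 40.4 | 22.6 |
| zeta | 1.00 | 1.4 | 20.6 |
| zeta | 2.00 | 6.5 | 26.7 |
| zeta | 3.00 | 12.5 | 29.5 |
| zeta | 4.00 | 17.6 | 30.0 |
| zeta | 5.00 | 22.9 | 28.7 |
| zeta | 6.00 | 27.4 | 26.7 |
| gamma | 0.500 | 0 | 11.4 |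
| gamma | 0.833 | 1.4 | 16.8 |
| gamma | 1.33 | 3.2 | 22.9 |
| gamma | 2.00 | 7.0 | 27.3 |
| gamma | 4.00 | 17.8 | 29.2 |
| gamma | 6.00 | 27.7 | 27.2 |

(scatter of a reading: 0.5 percentage points)

- the stated concentrations are those of everything mixed, before any reaction; amounts are the same in each set-up
- what may be going on: substrate + catalyst <-> target + catalyst; substrate <-> isomer of the product; precatalyst -> catalyst
- the feed brings no volume worth counting
- the earlier runs were made in a closed, stirred flask

1. the set-up with the highest share of target in all that became target or isomer of the product, at the outlet or at the end ("none" if the first two lie within 2 percentage points) (north-east / north / west / east / none)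
2. share of target in all that became target or isomer of the product, at the outlet or at the end, north-east
3. share of target in all that became target or isomer of the product, at the outlet or at the end, north
4. share of target in all that became target or isomer of the product, at the outlet or at the end, west
5. share of target in all that became target or isomer of the product, at the outlet or at the end, east

I look first for the concentration that sets the order. At 6.00 h, the runs charged with 0.30 M, 0.42 M and 0.66 M show target at 27.8%, 27.4% and 27.7%. Fractions of the charge do not follow the charge, so I read target formation as first order in substrate. Its pace then follows the catalyst, which comes from 15 mM of precatalyst in each run. This is a pseudo-first-order step.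

The first rung is the isomer of the product. The gamma run reads 11.4% at 0.500 h, which gives, with the way back not counted, a forward constant of about 0.242 h⁻¹. The zeta run reads highest at 4.00 h, and at its peak the isomer of the product neither gains nor loses. So the ratio read there, 0.573 with the scatter of its readings, is my isomer ratio, the isomer of the product per substrate once that branch balances. Together these readings give a relaxation time of 1.50 h.

The second rung is the catalyst. Target per hour per substrate reads 0.0465 h⁻¹ early in the gamma run. Between 5.00 h and 6.00 h in the epsilon run it reads 0.101 h⁻¹, about twice as much.

The last rung is target itself: that epsilon reading gives a clock of 9.92 h, longer than my relaxation time for the isomer branch. Late on, once the isomer of the product has balanced substrate, my rule is: share = target / (target + isomer ratio × substrate).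

East repeats the epsilon run, so I commit to 64.1%. West's 100 h is ten times that clock, so I put west highest.

The forecast names west: “West is best.” It gives west 72% (range 68% to 78%), north-east 62%, north 62% and east 64%.

The flasks give west 70.7%, north-east 63.6%, north 63.1% and east 64.4%, so west is best.

    substrate + catalyst ⇌ target + catalyst, rate k1*[substrate]*[catalyst] forward; the back reaction follows from the equilibrium constant (K = 1.36, k = 19.7 M⁻¹ h⁻¹)
    substrate ⇌ isomer of the product (K = 0.548, k = 0.282 h⁻¹)
    precatalyst → catalyst (k = 0.167 h⁻¹)

East has not come to rest at 10 h. Left for 100 h, its share reaches 71.3%, a further 6.9 percentage points. By my rule, target per substrate goes from 1.04 to 1.42. North-east ends with target at 39.5% and substrate at 37.9%, so the rule gives 64.5%, against its 63.6%. Left for 100 h, north-east also reaches 71.3%.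

The numbers in the tables come from a simulation on assumed constants; noise was put on by code.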